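**Strategy.** The cyclohexane is cut at C1–C2 and C4–C5 (C1 carbinol carbon, C2 aryl-bearing, C4 isopropenyl-bearing, numbered round the ring). Stripped of the C1 methyl and C2 aryl groups, the ring is 4-isopropenylcyclohexanone, which has a mirror plane through C1 and C4; the key step exploits this and builds it without stereocontrol: a homoprenyl Grignard reagent is acylated by acryloyl chloride (C1–C2) and the acyclic 1,6-dien-3-one is closed in the same flask by a Lewis-acid ene reaction (C4–C5) that also creates the isopropenyl group. Enantioselective α-chlorination then desymmetrises the ketone, the dearomatised diprenyl acylphloroglucinol displaces chloride at C2, and methyl addition sets C1.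

Key step: step 3

Remark: ketone 10 is mirror-symmetric, so its two α-methylene/β-methylene arms are equivalent; the arm formed by the acylation is the one numbered C2–C3, and the arm closed by the ene reaction is C6–C5.

Assumption: one enantiomer of the amine catalyst of step 4 is taken to select the α-methylene that leads to (2R,4S)-11; which one does so is to be established on the first run.

**Step 1**
Reactants: 1 phloroglucinol; 2 isobutyryl chloride
Product: 3 2-methyl-1-(2,4,6-trihydroxyphenyl)propan-1-one
Conditions: AlCl3, PhNO2, 65 °C
Reagents that add atoms: none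
Why: Friedel–Crafts acylation of the electron-rich triol, which should stop at mono-acylation because the chelated aryl ketone is deactivated.

**Step 2**
Reactants: 3 2-methyl-1-(2,4,6-trihydroxyphenyl)propan-1-one; 4 prenyl bromide (2 equiv)
Product: 5 3,5-dihydroxy-2-(2-methylpropanoyl)-6,6-bis(3-methylbut-2-en-1-yl)cyclohexa-2,4-dien-1-one
Conditions: NaOMe, MeOH, 0 °C to rt
Reagents that add atoms: none
Why: Base-mediated C-prenylation of the vinylogous acid, in which the second prenyl group can enter at the carbon already prenylated with loss of aromaticity (as in lupulone-type syntheses); the geminal isomer 5 is to be separated from the 3,5-diprenyl isomer by chromatography, and no stereocentre is formed.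

**Step 3**
Reactants: 6 5-bromo-2-methylpent-2-ene; 7 acryloyl chloride
Product: 10 4-(prop-1-en-2-yl)cyclohexan-1-one, via Grignard reagent 8 (not isolated), via dienone 9 (not isolated)
Conditions: Mg, Et2O; 7, Fe(acac)3 (cat.), −78 °C; then Me2AlCl (excess), CH2Cl2, −78 to 0 °C, one flask
Reagents that add atoms: none
Why: Magnesium insertion gives 8, whose iron-catalysed acylation by 7 at low temperature (ketone synthesis from a Grignard reagent and an acid chloride) makes the C1–C2 bond and delivers the polymerisation-prone dienone 9, which is therefore cyclised without isolation. Me2AlCl binds the enone oxygen and the trisubstituted alkene attacks the enone β-carbon C5 through C4 while an allylic methyl hydrogen passes to C6 (concerted, or via the tertiary cation and the aluminium enolate); this forms C4–C5 and turns the dimethylvinyl terminus into the isopropenyl group. The closest known reaction type is the Lewis-acid-promoted type 1 intramolecular ene cyclisation of a 1,6-diene carrying an enone enophile; the six-membered ring closes 6-endo-trig at the enone and exo with respect to the ene double bond. No stereocentre arises, because 10 has a mirror plane through C1 and C4 and C4 is only prostereogenic. The step needs acylation to outrun conjugate addition (low temperature, catalysis, acid chloride in excess) and proton transfer to outrun chloride capture or isopropylidene formation (Me2AlCl as proton-scavenging Lewis acid). The three-atom tether allows only the six-membered closure, and the alkene polarisation directs bond formation to its less substituted carbon C4.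

**Step 4**
Reactants: 10 4-(prop-1-en-2-yl)cyclohexan-1-one
Product: 11 (2R,4S)-2-chloro-4-(prop-1-en-2-yl)cyclohexan-1-one
Conditions: NCS, trans-4,5-diphenylimidazolidine (cat., as a single enantiomer chosen for 11), 2-nitrobenzoic acid (cat.), MeCN, −25 °C
Reagents that add atoms: N-chlorosuccinimide, O=C1CCC(=O)N1Cl
Why: Enamine-catalysed asymmetric α-chlorination of a cyclic ketone, in which the chiral amine distinguishes the two enantiotopic α-methylenes and thereby fixes C4 as (S) by catalyst control; axial delivery of chlorine to the enamine should place it trans to the equatorial isopropenyl group.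

**Step 5**
Reactants: 5 3,5-dihydroxy-2-(2-methylpropanoyl)-6,6-bis(3-methylbut-2-en-1-yl)cyclohexa-2,4-dien-1-one; 11 (2R,4S)-2-chloro-4-(prop-1-en-2-yl)cyclohexan-1-one
Product: 12 3,5-dihydroxy-2-(2-methylpropanoyl)-6,6-bis(3-methylbut-2-en-1-yl)-4-[(1R,5S)-2-oxo-5-(prop-1-en-2-yl)cyclohexyl]cyclohexa-2,4-dien-1-one
Conditions: K2CO3, NaI (cat.), acetone, 0 °C to rt
Reagents that add atoms: none
Why: Iodide-assisted SN2 C-alkylation of the only free ring carbon of the triketone enolate by the α-halo ketone; whatever the steric course at C2, this centre lies α to the ketone and should settle under the basic conditions as the cis-2,4-diequatorial isomer (thermodynamic control), C4 being untouched.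

**Step 6**
Reactants: 12 3,5-dihydroxy-2-(2-methylpropanoyl)-6,6-bis(3-methylbut-2-en-1-yl)-4-[(1R,5S)-2-oxo-5-(prop-1-en-2-yl)cyclohexyl]cyclohexa-2,4-dien-1-one
Product: 13 3,5-dihydroxy-4-[(1R,2R,5S)-2-hydroxy-2-methyl-5-(prop-1-en-2-yl)cyclohexyl]-2-(2-methylpropanoyl)-6,6-bis(3-methylbut-2-en-1-yl)cyclohexa-2,4-dien-1-one (target)
Conditions: MeMgBr (excess), CeCl3, THF, −78 to 0 °C; aq NH4Cl
Reagents that add atoms: methylmagnesium bromide, C[Mg]Br
Why: Cerium-modified Grignard 1,2-addition, in which the two enols are first deprotonated to a magnesium dienolate that shields the triketone; the methyl group should attack the remaining ketone from the equatorial direction, giving the axial hydroxyl cis to the equatorial aryl group, i.e. (1R), by substrate control.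

**Compound list**
1 | phloroglucinol (benzene-1,3,5-triol) | Oc1cc(O)cc(O)c1 | starting material
2 | isobutyryl chloride | CC(C)C(Cl)=O | starting material
3 | 2-methyl-1-(2,4,6-trihydroxyphenyl)propan-1-one | CC(C)C(=O)c1c(O)cc(O)cc1O | intermediate
4 | prenyl bromide (1-bromo-3-methylbut-2-ene) | CC(C)=CCBr | starting material
5 | 3,5-dihydroxy-2-(2-methylpropanoyl)-6,6-bis(3-methylbut-2-en-1-yl)cyclohexa-2,4-dien-1-one | CC(C)C(=O)C1=C(O)C=C(O)C(CC=C(C)C)(CC=C(C)C)C1=O | intermediate
6 | 5-bromo-2-methylpent-2-ene | CC(C)=CCCBr | starting material
7 | acryloyl chloride | C=CC(Cl)=O | starting material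
8 | (4-methylpent-3-en-1-yl)magnesium bromide | CC(C)=CCC[Mg]Br | intermediate
9 | 7-methylocta-1,6-dien-3-one | C=CC(=O)CCC=C(C)C | intermediate
10 | 4-(prop-1-en-2-yl)cyclohexan-1-one (achiral) | C=C(C)C1CCC(=O)CC1 | intermediate
11 | (2R,4S)-2-chloro-4-(prop-1-en-2-yl)cyclohexan-1-one | C=C(C)[C@H]1CCC(=O)[C@H](Cl)C1 | intermediate
12 | 3,5-dihydroxy-2-(2-methylpropanoyl)-6,6-bis(3-methylbut-2-en-1-yl)-4-[(1R,5S)-2-oxo-5-(prop-1-en-2-yl)cyclohexyl]cyclohexa-2,4-dien-1-one | C=C(C)[C@H]1CCC(=O)[C@@H](C2=C(O)C(CC=C(C)C)(CC=C(C)C)C(=O)C(C(=O)C(C)C)=C2O)C1 | intermediate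
13 | 3,5-dihydroxy-4-[(1R,2R,5S)-2-hydroxy-2-methyl-5-(prop-1-en-2-yl)cyclohexyl]-2-(2-methylpropanoyl)-6,6-bis(3-methylbut-2-en-1-yl)cyclohexa-2,4-dien-1-one | C=C(C)[C@H]1CC[C@@](C)(O)[C@@H](C2=C(O)C(CC=C(C)C)(CC=C(C)C)C(=O)C(C(=O)C(C)C)=C2O)C1 | target

**Total step count:** 6. **Longest linear sequence:** 4 steps (6 → 10 → 11 → 12 → 13; equally 1 → 3 → 5 → 12 → 13).

**Steps most likely to fail**

Step 3. The Grignard reagent may add in conjugate fashion to the acid chloride or to the enone just formed, and the dienone may polymerise before cyclisation. In the ring closure, chloride capture of the tertiary cation, proton loss towards the ring (isopropylidene) or a second carbonyl-ene closure of the product ketone onto its own isopropenyl group may compete. The fallback sets out from 6 and returns at 10, forming the two ring bonds in separate, well-precedented operations. The Grignard reagent from 6 is carboxylated with CO2 to 5-methylhex-4-enoic acid F1 and esterified (MeOH, H2SO4) to methyl 5-methylhex-4-enoate F2. An intermolecular EtAlCl2-promoted ene reaction with methyl acrylate then forms C4–C5 and gives the symmetric diester dimethyl 4-(prop-1-en-2-yl)heptanedioate F3. Dieckmann condensation (NaH, THF) closes C1–C2 to methyl 2-oxo-5-(prop-1-en-2-yl)cyclohexane-1-carboxylate F4, and Krapcho dealkoxycarbonylation (LiCl, wet DMSO, 150 °C) gives 10.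

Step 5. Substitution at the hindered secondary α-carbon may be slow, and O-alkylation of the triketone, dehydrohalogenation of the chloro ketone or its Favorskii contraction may take over. The fallback sets out from 3 and returns at 12, alkylating before the ring is dearomatised. The less hindered aromatic triol 3 is C-alkylated with 11 (K2CO3, NaI, acetone) to 2-methyl-1-{2,4,6-trihydroxy-3-[(1R,5S)-2-oxo-5-(prop-1-en-2-yl)cyclohexyl]phenyl}propan-1-one F5. Geminal diprenylation of F5 with 4 (NaOMe, MeOH) can then occur only at the single free ring carbon and should give 12.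

Step 4. The catalyst may discriminate poorly between the enantiotopic methylenes, and over-chlorination or chlorination of the isopropenyl group may occur. The fallback sets out from 10 and returns at 11. Enantioselective deprotonation of 10 with lithium bis[(R)-1-phenylethyl]amide in the presence of LiCl and Me3SiCl (THF, −78 °C) should give (S)-trimethyl{[4-(prop-1-en-2-yl)cyclohex-1-en-1-yl]oxy}silane F6. This is chlorinated regiospecifically with NCS to 11.

**Further compounds**
F1 | step 3 | 5-methylhex-4-enoic acid | CC(C)=CCCC(=O)O
F2 | step 3 | methyl 5-methylhex-4-enoate | CC(C)=CCCC(=O)OC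
F3 | step 3 | dimethyl 4-(prop-1-en-2-yl)heptanedioate | C=C(C)C(CCC(=O)OC)CCC(=O)OC
F4 | step 3 | methyl 2-oxo-5-(prop-1-en-2-yl)cyclohexane-1-carboxylate | C=C(C)C1CCC(=O)C(C(=O)OC)C1
F5 | step 5 | 2-methyl-1-{2,4,6-trihydroxy-3-[(1R,5S)-2-oxo-5-(prop-1-en-2-yl)cyclohexyl]phenyl}propan-1-one | C=C(C)[C@H]1CCC(=O)[C@@H](c2c(O)cc(O)c(C(=O)C(C)C)c2O)C1
F6 | step 4 | (S)-trimethyl{[4-(prop-1-en-2-yl)cyclohex-1-en-1-yl]oxy}silane | C=C(C)[C@H]1CCC(O[Si](C)(C)C)=CC1
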